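(The numbers in the tables stem from a simulated flask for substances that don't exist; noise was put on by code.)

Dusk ends higher than noon, at 72.2% against 58.4% of the substrate charged, with the same substrate and second nucleophile in both and more first nucleophile in dusk.

all flasks: second nucleophile 0.255 M

|  | substrate | first nucleophile | remark | time |
|---|---|---|---|---|
| noon | 0.51 M | 0.55 M | run made earlier |  |
| winter | 0.51 M | 0.87 M | run made earlier |  |
| dusk | 0.51 M | 0.94 M | run made earlier |  |
| midnight | 1.3 M | 0.561 M | run made earlier |  |
| north-east | 2.0 M | 1.20 M |  | 8.0 min |
| north | 0.51 M | 0.561 M |  | 8.0 min |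

| run | time / min | target / % | substrate / % |
|---|---|---|---|
| noon | 0.667 | 46.5 | 14.0 |
| noon | 2.00 | 57.3 | 0.7 |
| noon | 4.00 | 58.2 | 0 |
| noon | 6.00 | 59.0 | 0.9 |
| noon | 8.00 | 58.4 | 0.2 |
| winter | 1.50 | 68.3 | 1.3 |
| winter | 3.00 | 70.6 | 0 |
| winter | 5.00 | 70.7 | 0.2 |
| winter | 6.00 | 71.7 | 0.1 |
| winter | 8.00 | 70.2 | 0 |
| dusk | 0.667 | 58.6 | 14.6 |
| dusk | 2.00 | 70.9 | 0.5 |
| dusk | 4.00 | 71.1 | 0 |
| dusk | 6.00 | 71.7 | 0.1 |
| dusk | 8.00 | 72.2 | 0 |
| midnight | 0.667 | 37.4 | 14.7 |
| midnight | 1.33 | 41.4 | 2.1 |
| midnight | 2.50 | 42.2 | 0.1 |
| midnight | 4.00 | 41.4 | 0 |
| midnight | 8.00 | 41.5 | 0.1 |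

(each reading ± 0.5 percentage points)

* which one finishes higher in amount of target, in percent of the substrate charged ("neither" within 2 percentage points) (north-east / north / neither)
* amount of target at the end, in percent of the substrate charged, north-east
* amount of target at the end, in percent of the substrate charged, north

- a reading or a percentage of target counts all its forms, free or not

How long must these flasks run? Not long. At 0.667 min, substrate reads 14.0% in noon, 14.6% in dusk and 14.7% in midnight, and noon reads 0% at 4.00 min. So within 8.0 min the question is where the substrate went, not how fast.

Then what do you count? Turnovers. I take each target to carry one first nucleophile. The ceiling of north-east is 60.0%: the first nucleophile charged as a fraction of the substrate charged. That makes first nucleophile the limiting reagent in north-east.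

But noon, with a ceiling of 108%, reads 58.4%. Why trust a ceiling? It is a bound and tells nothing about reaching it, so I need a run that stands under its own. Midnight has a ceiling of 43.2% and reads 41.5%, so 96.2% of its first nucleophile went to target.

Your number? Carrying that reading over, north-east gives 57.7%. This is the weak spot, since north-east has a higher ceiling than midnight and its spent share may differ.

And north? Its substrate and second nucleophile are noon's and its first nucleophile is 0.561 M against 0.55 M, so I take noon's reading, about 58.4%. The gap of 0.7 percentage points is under 2 points, so I say neither.

The forecast says neither, with 58.5% for north-east (56% to 60%) and 59% for north (58% to 60%). In its words, “North is nearly noon”. Its north-east figure comes from fitted relative rates and stands 0.8 points above mine.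

The flasks give neither: north-east 58.2%, north 58.8%.

    second nucleophile + target ⇌ idle adduct, settled at all times (K = 8.80 /M)
    intermediate → solvolysis product (k = 0.0640 /s)
    substrate → intermediate (k = 0.0480 /s)
    2 second nucleophile → homo dimer (k = 0.450 /M/s)
    first nucleophile + intermediate → target (k = 0.300 /M/s)
    second nucleophile + intermediate → other capture product (k = 0.510 /M/s)

North-east keeps 3.1% of its first nucleophile, and the ceiling times the spent share gives 58.1%. With first nucleophile held at its charged level, the same flask reaches 82.2% instead of 58.2%, so its falling level is the main reason. The neighbour of north with substrate raised to 0.87 M has a ceiling of 64.5% and keeps 20% of its first nucleophile, which gives 51.6%; that neighbour ends at 51.8%.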